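**Retrosynthetic overview**
1. The acetate is put on last. The key cut is C3–C4, between an aldehyde carbon and the β-carbon of an acrylate. Both are natural acceptors, so an (E)-β-triflyloxy acrylate is turned into a β-chromio acrylate (β-acyl vinyl anion, d3 synthon). A chiral Ni/Cr catalyst sets C4 and the E alkene geometry is kept.
2. The aldehyde comes from a tert-butyl thioester. The tertiary carbinol C4' comes from Rh/BINAP-controlled 1,2-addition of AlMe3 to a 4-substituted cyclohexenone.
3. The only ring is made once, by enamine-catalysed Michael addition to methyl vinyl ketone and aldol condensation. This sets C1'.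
4. C6 comes from an iminium-catalysed Mukaiyama–Michael addition of a silyl ketene thioacetal to crotonaldehyde.
5. The triflate comes from methyl hex-5-enoate by cross-metathesis, formylation and E-selective O-triflation.

Assumption: locants are C1 (ester), C2=C3, C4 (acetoxy carbon), C5 (CH2), C6 (methyl-bearing CH) and C1'–C6' for the ring (C1' carries the chain, C4' the OH); the ligand enantiomer for the Ni/Cr coupling is chosen to deliver 16, the sense of induction of every other chiral catalyst is taken from its closest published model, and both antipodes of each are accessible.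

**Step 1**
Reactants: 1 S-tert-butyl thioacetate
Product: 2 tert-butyl{[1-(tert-butylsulfanyl)ethenyl]oxy}dimethylsilane
Conditions: LiN(iPr)2, THF/DMPU, −78 °C; TBSCl, −78 °C to rt
Reagents that add atoms: tert-butyldimethylsilyl chloride, CC(C)(C)[Si](C)(C)Cl
Why: Kinetic enolisation and O-silylation of a thioester (silyl ketene thioacetal formation) is routine, and no stereocentre is made.

**Step 2**
Reactants: 2 tert-butyl{[1-(tert-butylsulfanyl)ethenyl]oxy}dimethylsilane; 3 (E)-crotonaldehyde
Product: 4 S-tert-butyl (3S)-3-methyl-5-oxopentanethioate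
Conditions: (2R,5R)-5-benzyl-2-tert-butyl-3-methylimidazolidin-4-one·Cl3CCO2H (20 mol %), CH2Cl2, H2O (2 equiv), −55 °C
Reagents that add atoms: none
Why: In this iminium-catalysed Mukaiyama–Michael addition the catalyst shields one face of the E-iminium ion of 3, so the soft thioacetal adds 1,4 from the open face and sets C6 (the antipode gives the R product with indoles for the same priority pattern, so this one gives 3S).

**Step 3**
Reactants: 4 S-tert-butyl (3S)-3-methyl-5-oxopentanethioate; 5 methyl vinyl ketone
Product: 7 S-tert-butyl (3R)-3-[(1S)-4-oxocyclohex-2-en-1-yl]butanethioate, via keto aldehyde 6 (not isolated)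
Conditions: 5 (1.5 equiv), (S)-2-[methoxy(diphenyl)methyl]pyrrolidine (5 mol %), ethyl 3,4-dihydroxybenzoate (20 mol %), neat, 4 °C; then (PhCH2)2NH2+ CF3CO2− (0.3 equiv), toluene, 50 °C
Reagents that add atoms: none
Why: This is an enamine-catalysed Michael addition followed by intramolecular aldol condensation (organocatalytic Robinson-type annulation), in which the bulky pyrrolidine substituent blocks one enamine face so C1' is set S under catalyst control as in the citronellal-to-bisabolane series, and the mild ammonium salt closes the ring without harming the thioester.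

**Step 4**
Reactants: 7 S-tert-butyl (3R)-3-[(1S)-4-oxocyclohex-2-en-1-yl]butanethioate
Product: 8 S-tert-butyl (3R)-3-[(1S,4R)-4-hydroxy-4-methylcyclohex-2-en-1-yl]butanethioate
Conditions: [Rh(cod)Cl]2 (2.5 mol %), (S)-BINAP (6 mol %), AlMe3 (1.5 equiv), THF, 0 °C to rt; aq. Rochelle salt
Reagents that add atoms: trimethylaluminium, C[Al](C)C
Why: In this rhodium/BINAP-catalysed face-selective 1,2-addition of AlMe3 to a cyclic enone the ligand picks the carbonyl face (methyl syn to the chain, OH trans, C4' = R), which matches the intrinsic axial attack, while the hindered thioester should survive AlMe3 in THF at this temperature.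

**Step 5**
Reactants: 8 S-tert-butyl (3R)-3-[(1S,4R)-4-hydroxy-4-methylcyclohex-2-en-1-yl]butanethioate
Product: 9 (3R)-3-[(1S,4R)-4-hydroxy-4-methylcyclohex-2-en-1-yl]butanal
Conditions: iBu2AlH (2.3 equiv), CH2Cl2, −78 °C; aq. Rochelle salt
Reagents that add atoms: none
Why: Hydride reduction of the thioester stops at the aluminium hemithioacetal at −78 °C and gives the aldehyde on work-up, the first equivalent only deprotonates the alcohol, and no stereocentre is touched.

**Step 6**
Reactants: 10 methyl hex-5-enoate; 11 2-methylbut-2-ene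
Product: 12 methyl 6-methylhept-5-enoate
Conditions: second-generation Grubbs catalyst (1 mol %), 11 as solvent, 35 °C
Reagents that add atoms: none
Why: Olefin cross-metathesis of a terminal alkene in excess 2-methylbut-2-ene installs the dimethylvinyl terminus cleanly because the trisubstituted product no longer reacts.

**Step 7**
Reactants: 12 methyl 6-methylhept-5-enoate
Product: 13 methyl 2-formyl-6-methylhept-5-enoate (mainly enol, stereocentre labile)
Conditions: NaH (1.5 equiv), HCO2Me (3 equiv), THF, 0 °C to rt; aq. HCl
Reagents that add atoms: methyl formate, COC=O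
Why: This crossed Claisen condensation with non-enolisable methyl formate is driven by deprotonation of the product, whose α-carbon becomes sp2 in the next step.

**Step 8**
Reactants: 13 methyl 2-formyl-6-methylhept-5-enoate
Product: 14 methyl (2E)-6-methyl-2-{[(trifluoromethanesulfonyl)oxy]methylidene}hept-5-enoate
Conditions: Tf2O (1.2 equiv), aq. Me4NOH, toluene, 0 °C
Reagents that add atoms: triflic anhydride, O=S(=O)(OS(=O)(=O)C(F)(F)F)C(F)(F)F
Why: O-triflation of the enolate with a non-chelating tetramethylammonium counter-ion gives the E enol triflate (OTf trans to the ester), as known for acetoacetate-type enolates, whereas a chelating lithium or sodium ion would give Z.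

**Step 9 (key step)**
Reactants: 9 (3R)-3-[(1S,4R)-4-hydroxy-4-methylcyclohex-2-en-1-yl]butanal; 14 methyl (2E)-6-methyl-2-{[(trifluoromethanesulfonyl)oxy]methylidene}hept-5-enoate
Product: 16 methyl (2E)-2-{(2S,4R)-2-hydroxy-4-[(1S,4R)-4-hydroxy-4-methylcyclohex-2-en-1-yl]pentylidene}-6-methylhept-5-enoate, via alkenylchromium dichloride 15 (not isolated)
Conditions: CrCl2 (10 mol %), N-[2-(4-isopropyl-4,5-dihydro-1,3-oxazol-2-yl)-6-methylphenyl]methanesulfonamide (11 mol %, whichever enantiomer leads to C4 = S), 1,8-bis(dimethylamino)naphthalene (11 mol %), NiCl2·(2,9-dimethyl-1,10-phenanthroline) (2 mol %), Mn (2 equiv), Cp2ZrCl2 (1.2 equiv), LiCl (2 equiv), MeCN, rt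
Reagents that add atoms: none
Why: In this catalytic asymmetric Nozaki–Hiyama–Kishi coupling zerovalent nickel inserts into the C–OTf bond with retention and passes the alkenyl group to chromium, so the normally electrophilic acrylate β-carbon becomes a β-acyl vinyl anion that adds to the equally electrophilic aldehyde carbon of 9, the chiral sulfonamide directs Re-face attack (C4 = S) over the remote C6 centre, and the weakly basic organochromium tolerates the free tertiary alcohol and the ester.

**Step 10**
Reactants: 16 methyl (2E)-2-{(2S,4R)-2-hydroxy-4-[(1S,4R)-4-hydroxy-4-methylcyclohex-2-en-1-yl]pentylidene}-6-methylhept-5-enoate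
Product: 17 methyl (2E)-2-{(2S,4R)-2-acetoxy-4-[(1S,4R)-4-hydroxy-4-methylcyclohex-2-en-1-yl]pentylidene}-6-methylhept-5-enoate
Conditions: Ac2O (1.2 equiv), pyridine, DMAP (5 mol %), CH2Cl2, 0 °C
Reagents that add atoms: acetic anhydride, CC(=O)OC(C)=O
Why: This O-acylation is selective for the secondary allylic alcohol because the tertiary one is too hindered at 0 °C, and C4 keeps its configuration since only the O–H bond is broken.

**Compound list**
1 | S-tert-butyl thioacetate | CC(=O)SC(C)(C)C | starting material
2 | tert-butyl{[1-(tert-butylsulfanyl)ethenyl]oxy}dimethylsilane | C=C(O[Si](C)(C)C(C)(C)C)SC(C)(C)C | intermediate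
3 | (E)-crotonaldehyde | C/C=C/C=O | starting material
4 | S-tert-butyl (3S)-3-methyl-5-oxopentanethioate | CC(C)(C)SC(=O)C[C@@H](C)CC=O | intermediate
5 | methyl vinyl ketone (but-3-en-2-one) | CC(=O)C=C | starting material
6 | S-tert-butyl (3R,4S)-4-formyl-3-methyl-7-oxooctanethioate | CC(C)(C)SC(=O)C[C@@H](C)[C@@H](C=O)CCC(C)=O | intermediate
7 | S-tert-butyl (3R)-3-[(1S)-4-oxocyclohex-2-en-1-yl]butanethioate | CC(C)(C)SC(=O)C[C@@H](C)[C@H]1C=CC(=O)CC1 | intermediate
8 | S-tert-butyl (3R)-3-[(1S,4R)-4-hydroxy-4-methylcyclohex-2-en-1-yl]butanethioate | CC(C)(C)SC(=O)C[C@@H](C)[C@H]1C=C[C@](C)(O)CC1 | intermediate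
9 | (3R)-3-[(1S,4R)-4-hydroxy-4-methylcyclohex-2-en-1-yl]butanal | O=CC[C@@H](C)[C@H]1C=C[C@](C)(O)CC1 | intermediate
10 | methyl hex-5-enoate | COC(=O)CCCC=C | starting material
11 | 2-methylbut-2-ene | CC=C(C)C | starting material
12 | methyl 6-methylhept-5-enoate | COC(=O)CCCC=C(C)C | intermediate
13 | methyl 2-formyl-6-methylhept-5-enoate | COC(=O)C(C=O)CCC=C(C)C | intermediate
14 | methyl (2E)-6-methyl-2-{[(trifluoromethanesulfonyl)oxy]methylidene}hept-5-enoate | COC(=O)/C(=C/OS(=O)(=O)C(F)(F)F)CCC=C(C)C | intermediate
15 | (E)-β-(dichlorochromio)acrylate from 14 (chiral ligand omitted) | COC(=O)/C(=C/[Cr](Cl)Cl)CCC=C(C)C | intermediate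
16 | methyl (2E)-2-{(2S,4R)-2-hydroxy-4-[(1S,4R)-4-hydroxy-4-methylcyclohex-2-en-1-yl]pentylidene}-6-methylhept-5-enoate | COC(=O)/C(=C/[C@H](C[C@@H](C)[C@H]1C=C[C@](C)(O)CC1)O)CCC=C(C)C | intermediate
17 | methyl (2E)-2-{(2S,4R)-2-acetoxy-4-[(1S,4R)-4-hydroxy-4-methylcyclohex-2-en-1-yl]pentylidene}-6-methylhept-5-enoate | COC(=O)/C(=C/[C@H](C[C@@H](C)[C@H]1C=C[C@](C)(O)CC1)OC(C)=O)CCC=C(C)C | target

**Step count**
Total: 10 steps. Longest linear sequence: 7 steps (1, 2, 3, 4, 5, 9, 10).

**Steps most likely to fail**

Step 9.
- Risks: nickel-mediated homocoupling of the electron-poor triflate; partial loss of E geometry, where the Z isomer would lactonise to a separable butenolide; and the need to establish the sense of induction for this ligand/substrate pair.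
- Fallback: it sets out from 9 and returns at 16. A Me2Zn/ProPhenol-catalysed addition of methyl propiolate to the Re face of 9 gives the γ-hydroxy ynoate F1.
- Trans-hydroalumination with NaAlH2(OCH2CH2OMe)2 in THF at −72 °C, followed by an I2 quench, gives the (Z)-α-iodo enoate F2.
- A Pd(dppf)Cl2-catalysed Negishi coupling of F2 with (4-methylpent-3-en-1-yl)zinc bromide proceeds with retention and gives 16.

Step 4.
- Risks: methyl transfer to, or rhodium insertion into, the thioester; and a mismatch between the ligand and the C1' centre.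
- Fallback: it sets out from 7 and returns at 9. Dimethylsulfonium methylide (Me3S+ I−, NaH, DMSO/THF) attacks the enone carbonyl axially and gives the vinyl spiro-epoxide F3, with oxygen trans to the chain.
- Excess LiEt3BH opens F3 at its CH2 group and reduces the thioester, giving the diol F4.
- TEMPO/PhI(OAc)2 oxidises only the primary alcohol of F4 and gives 9.

Step 8.
- Risks: an incomplete E/Z ratio, and retro-Claisen cleavage of 13 in aqueous base.
- Fallback: it sets out from 13 and returns at 16. TsCl, N-methylimidazole and Et3N in MeCN (the amine-base, E-selective tosylation of α-formyl esters) give the enol tosylate F5.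
- LiI in acetone exchanges the tosylate by addition–elimination and gives the vinyl iodide F6.
- F6 replaces 14 in the Ni/Cr coupling with 9 and gives 16.

**Further compounds**
F1 | step 9 | methyl (4S,6R)-4-hydroxy-6-[(1S,4R)-4-hydroxy-4-methylcyclohex-2-en-1-yl]hept-2-ynoate | COC(=O)C#C[C@H](C[C@@H](C)[C@H]1C=C[C@](C)(O)CC1)O
F2 | step 9 | methyl (2Z,4S,6R)-4-hydroxy-6-[(1S,4R)-4-hydroxy-4-methylcyclohex-2-en-1-yl]-2-iodohept-2-enoate | COC(=O)/C(I)=C/[C@H](C[C@@H](C)[C@H]1C=C[C@](C)(O)CC1)O
F3 | step 4 | S-tert-butyl (3R)-3-[(3R,6S)-1-oxaspiro[2.5]oct-4-en-6-yl]butanethioate | CC(C)(C)SC(=O)C[C@@H](C)[C@H]1C=C[C@]2(OC2)CC1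
F4 | step 4 | (3R)-3-[(1S,4R)-4-hydroxy-4-methylcyclohex-2-en-1-yl]butan-1-ol | OCC[C@@H](C)[C@H]1C=C[C@](C)(O)CC1
F5 | step 8 | methyl (2E)-6-methyl-2-{[(4-methylbenzenesulfonyl)oxy]methylidene}hept-5-enoate | COC(=O)/C(=C/OS(=O)(=O)c1ccc(C)cc1)CCC=C(C)C
F6 | step 8 | methyl (2E)-2-(iodomethylidene)-6-methylhept-5-enoate | COC(=O)/C(=C/I)CCC=C(C)C
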